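The numbers were set for the occasion; the result is computed.

A half-life of 0.74 h for the target under over-reaction, short against a run of 6.0 h, is the number this flask turns on.

solid substrate 0.25 M; reagent 0.325 M; free catalyst 6.0 mM; time 6.0 h

    catalyst intermediate C → free catalyst + target (k1 = 0.0353 s⁻¹)
    free catalyst + target → free catalyst + over-reaction product (k2 = 0.0433 M⁻¹ s⁻¹)
    reagent + catalyst intermediate B ⇌ catalyst intermediate C (K3 = 160 M⁻¹, k3 = 0.155 M⁻¹ s⁻¹)
    starting material + free catalyst ⇌ catalyst intermediate A (K4 = 1.9 M⁻¹, k4 = 16.2 M⁻¹ s⁻¹)
    solid substrate ⇌ starting material, rate k5*(cs5 - [starting material]) while solid is left; crystals form when [starting material] > cs5 (cs5 = 28 mM, k5 = 2.22 × 10⁻⁴ s⁻¹)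
    catalyst intermediate A ⇌ catalyst intermediate B (K6 = 0.783, k6 = 0.0513 s⁻¹)

- as a solid, counted per litre of solution: solid substrate
- at the start none of the solid substrate is in solution
- run time (flask): 6.0 h

- south: doubling the solubility in step 5, all else as stated
- north-east: doubling the dissolution coefficient of step 5, all else as stated
- east: doubling the amount of reagent, all else as stated
- south-west: doubling the amount of free catalyst, all else as stated

* the target standing at 6.0 h, as a percentage of the solid substrate charged
* the change that raises the amount of target at 6.0 h, in percent of the solid substrate charged most ("none" if none brings more than 2 percentage points) (south / north-east / east / south-west / none)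
* amount of target at 6.0 h, in percent of the solid substrate charged, after north-east

The bench rule is to find the limiting reagent, here the solid substrate at 0.25 M against 0.325 M of reagent, and to count what dissolves as target. Applied honestly, that gives at most 53.7 % of the charge, the most step 5 can deliver into a solution kept empty. The rule stops at a ratio of given numbers: the run lasts 8.11 target half-lives of step 2 alone with free catalyst as charged, so the substrate balance has to carry the over-reaction product.

We therefore balance the target itself. Free catalyst multiplies both the target's making and the target's loss, so free catalyst cancels from their ratio. Binding of starting material relaxes faster than catalyst intermediate A moves on, and catalyst intermediate C goes on faster than it falls back, so we treat binding as an equilibrium and count catalyst intermediate B's two exits, with reagent as charged: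

share of catalyst intermediate B going on = 43.5 %

1.9 M⁻¹ × 0.0513 s⁻¹ × 43.5 % / 0.0433 M⁻¹ s⁻¹ = 0.978

This is the standing ratio, target over starting material while both hold still (a selectivity factor). Setting dissolution equal to catalytic consumption, with free catalyst as charged, gives the starting material, and the ratio gives the target:

consumption constant = 2.54 × 10⁻⁴ s⁻¹

starting material = 28 mM × 2.22 × 10⁻⁴ s⁻¹ / (2.22 × 10⁻⁴ s⁻¹ + 2.54 × 10⁻⁴ s⁻¹) = 13.1 mM

target = 0.978 × 13.1 mM = 5.11 % of the charge

The same lines give, for south, 10.2 %; for north-east, 6.97 %; for east, 5.88 %; and for south-west, 3.33 %. We commit to south, the highest of these.

The forecast gave 4.9 % (from 4.3 % to 5.6 %), a little below ours, named south as the best change and gave 6.5 % after north-east, reasoning that “Target therefore tracks the feed rate divided by free catalyst”. The simulation gives 4.88 %, south as the best change with a gain of 4.5 percentage points, and 6.36 % after north-east.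

At 6.00 h this flask reads a target-to-starting-material ratio of 0.853, and the standing ratio with the reagent then left is 0.867. The neighbour with 0.0015 M of free catalyst reads 0.610 against 0.939; its target half-life by step 2 alone, with free catalyst as charged, is 2.96 h, half of the run. Our flask is not at rest: 70.1 % of the solid substrate remains at 6.00 h. In our flask at 60.0 h the target stands at 0 %, over-reaction product at >99.9 %, and reagent at 23.1 %.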